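The numbers are those of an exercise; the flask was simulated.

I decided to judge these flasks by one comparison, the two ways an open intermediate can end, and to set the rest of the scheme aside.

    substrate ⇌ open intermediate (K1 = 1.0, k1 = 0.29 h⁻¹)
    partner → second intermediate (k2 = 0.16 h⁻¹)
    open intermediate + second intermediate → target (k3 = 46 M⁻¹ h⁻¹)
    2 open intermediate → homo product (k4 = 39 M⁻¹ h⁻¹)
    open intermediate → side product (k5 = 0.050 h⁻¹)

| setting | maple | birch | cedar | larch |
|---|---|---|---|---|
| substrate | 22 mM (fed, over 20 h) | 22 mM | 22 mM | 22 mM |
| partner | 1.20 equiv | 1.20 equiv (in portions, 3, over 20 h) | 1.20 equiv (fed, over 20 h) | 1.20 equiv |
| time | 30 h | 30 h | 30 h | 30 h |
| remark | all else is in the flask from the start; the feed brings no volume worth counting | first portion at the start, last at 20 h | all else is in the flask from the start; the feed brings no volume worth counting | everything together at the start |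

- the flask with the highest amount of target, in percent of the substrate charged ("all alike" if they lie within 1.5 percentage points) (maple / birch / cedar / larch / all alike)
- final target, as a percentage of the substrate charged, in maple
- final target, as a percentage of the substrate charged, in birch
- final target, as a percentage of the substrate charged, in cedar
- final target, as a percentage of the substrate charged, in larch

- a species is counted by the substrate in it: one homo product counts as two
- where a step has two of a species, its rate is k times that concentration squared, and two are used at each turn
- run time (maple): 30 h

The two clocks on an open intermediate are the trapping time, a pseudo-first-order lifetime equal to the reciprocal of the target step's constant times [second intermediate], and the pairing time, the reciprocal of the doubled homo constant times [open intermediate]. They are equal when [second intermediate]/[open intermediate] stands at the crossover ratio, the doubled homo constant over the target constant, 1.70. Above it, trapping is the quicker end. The side step has a clock of 20.0 h, which I set aside to keep the reckoning simple, and the way back I carried in cedar's reckoning alone, as a pool shared with substrate.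

I reckoned with the fraction left, at the partner's lifetime 6.25 h, when 0.368 of a partner portion charged at the start remains. In maple that allows up to 16.7 mM of second intermediate, and if trapping balances the substrate feed, [open intermediate] is 1.43 mM, so the ratio is 11.7, above the crossover. In cedar, averaging the fraction left over the feed's ages gives 3.04 mM. Substrate and open intermediate share their pool equally, and with pairing as the pool's loss, [open intermediate] is 2.99 mM, which means that 27.2% of the pool remains. The ratio is then 1.02, below the crossover. I stopped there, expecting maple above cedar, without yields.

The forecast held that “that intermediate should be kept low while the second intermediate is plentiful” and gave 76% for maple, 52% for larch, 31% for birch and 24% for cedar.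

The simulation gave 77.6% for maple, the highest, then 60.1% for larch, 36.6% for birch and 31.1% for cedar.

Maple at 15.0 h read a ratio of 12.6, with target at 40.1% and homo product at 4.55%. Cedar at 20.0 h read 35.0, also above the crossover, but homo product already stood at 56.9%, and cedar's target step had done 13% of its turnover by 6.00 h. The homo step carries part of the difference between maple and cedar: taken away, it left that difference at 17 percentage points instead of 47 points.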